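(The readings are simulated on assumed constants, and the scatter is random.)

In a one-step world, Sub + Rgt → Prd, a flask that runs to its end holds as much Prd as its smaller charge. The flasks below test that picture.

| flask | Sub | Rgt | time |
|---|---|---|---|
| oak | 150 mM | 120 mM |  |
| maple | 75.0 mM | 45.0 mM |  |
| elm | 220 mM | 120 mM |  |
| larch | 150 mM | 360 mM |  |
| ash | 300 mM | 60.0 mM | 30 min |

| run | time / min | [Prd] / mM |
|---|---|---|
| oak run | 1.1 | 8.2 |
| oak run | 3.3 | 21.2 |
| oak run | 6.2 | 31.1 |
| oak run | 9.9 | 40.3 |
| oak run | 14 | 46.1 |
| oak run | 19 | 50.6 |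
| oak run | 24 | 51.7 |
| oak run | 30 | 53.9 |
| maple run | 1.1 | 2.9 |
| maple run | 3.3 | 7.6 |
| maple run | 6.2 | 10.8 |
| maple run | 9.9 | 15.2 |
| maple run | 14 | 16.5 |
| maple run | 19 | 18.4 |
| maple run | 24 | 19.9 |
| maple run | 30 | 20.6 |
| elm run | 1.1 | 11.3 |
| elm run | 3.3 | 27.0 |
| elm run | 6.2 | 40.2 |
| elm run | 9.9 | 49.4 |
| elm run | 14 | 52.7 |
| elm run | 19 | 53.7 |
| elm run | 24 | 55.6 |
| elm run | 30 | 54.4 |
| larch run | 1.1 | 14.3 |
| larch run | 3.3 | 31.0 |
| larch run | 6.2 | 47.8 |
| larch run | 9.9 | 58.5 |
| larch run | 14 | 62.2 |
| larch run | 19 | 67.0 |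
| larch run | 24 | 67.6 |
| larch run | 30 | 69.4 |

(standard deviation of a reading: 0.8 mM)

- Overall: Sub + Rgt -> Prd.
- Constant volume, constant temperature.
- A reading of a species includes what of it is bound.
- "The second partner" is Rgt.
- An order is taken over about fifteen percent of the charge, up and down.

1. order of the initial rate in [Rgt], near the charge of the oak run, the rate being that where two percent of its Sub are Prd
2. order of the initial rate in [Sub], near the charge of the oak run, the rate being that where two percent of its Sub are Prd (one fixed amount of Prd, the same in the runs compared)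
3. Prd in the ash run at 30 min, as a share of the Sub charged

In the first instants the rates reflect the charges. At 1.1 min, the first reading, oak holds 8.2 mM of Prd. At that same time larch, with Rgt at 360 mM, holds 1.74 times the Prd of oak, and elm, with Sub at 220 mM, holds 1.38 times the Prd of oak. Over these wide steps the first readings give orders of 0.506 in Rgt and 0.837 in Sub. That is the reckoning here, though the orders near oak's charge may differ from these.

In the middle of the run, at 9.9 min, oak reads 40.3 mM of Prd, a quarter of its Sub charge, and the question becomes what else uses the partners. Two rates at one moment can be compared: Prd-making against a competing loss, taken here to use one Sub per Rgt. The last readings show what share of the smaller charge has become Prd in each flask.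

At the end these shares read close to one another. Rgt is the limiting reagent in oak, and the last reading is 0.449 of that charge. Maple gives 0.458, elm 0.453 and larch, whose smaller charge is Sub, 0.463, while Rgt over Sub ranges from 0.545 to 2.40. Oak still climbs from 51.7 mM to 53.9 mM, so last readings sit low, and the highest is taken: larch's last reading over its Sub charge, the branching share φ = 0.463, a reading good to about 0.00533.

Ash ends with 0.240 M of Sub on that one-to-one count, more than elm's 0.100 M. Elm reads 52.7 mM at 14 min and 54.4 mM at 30 min, so ash is taken as finished by 30 min. Then φ times its Rgt gives 0.0278 M, or 9.25 % of its Sub.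

The forecast gave 0.45 (0.2 to 0.7) for the order in Rgt, 1.1 (0.8 to 1.4) for the order in Sub, above the Sub order here, and 9.2 % (8 % to 10.5 %) for ash, saying of ash that “it should be finished by 30 min”.

The flask gives 0.57 and 0.87 for the orders, and 9.24 % for ash, which is 0.462 of its Rgt charge as Prd.

    Sub + Rgt → Prd (3.018 L mol⁻¹ min⁻¹)
    Sub + Rgt → Sid (3.516 L mol⁻¹ min⁻¹)
    Sub + Rgt ⇌ Sub.Rgt, settled at all times (14.20 L mol⁻¹)
    2 Rgt ⇌ Rgt2, settled at all times (49.00 L mol⁻¹)

Sub and Rgt leave by two steps of one form, to Prd with 3.02 L mol⁻¹ min⁻¹ and to Sid with 3.52 L mol⁻¹ min⁻¹. In elm, φ times the Rgt charge is 0.0555 M, and a quarter of its Sub, 0.0550 M, stands at nearly all of that amount. Elm reaches this mark at 20.8 min.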